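In a one-step world, with rate k[substrate][reagent][free catalyst] and with [reagent] and [free catalyst] held fixed, the percent of target does not change with the substrate charged.

| flask | substrate | reagent | free catalyst | remark | time |
|---|---|---|---|---|---|
| theta | 0.10 M | 0.21 M (in portions, 3) | 11 mM | run made earlier; portions every 4.0 h |  |
| gamma | 0.10 M | 0.69 M (in portions, 3) | 11 mM | run made earlier; portions every 4.0 h |  |
| zeta | 0.10 M | 0.15 M (in portions, 3) | 25 mM | run made earlier; portions every 4.0 h |  |
| birch | 0.10 M | 0.150 M (in portions, 3) | 11 mM | the portions of reagent follow each other after 4.0 h, the first at the start | 25 h |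
| alder | 0.20 M | 0.600 M (in portions, 3) | 40 mM | the portions of reagent follow each other after 4.0 h, the first at the start | 25 h |
| elm | 0.10 M | 0.150 M (in portions, 3) | 40 mM | the portions of reagent follow each other after 15 h, the first at the start | 25 h |
| ash | 0.15 M | 0.150 M (in portions, 3) | 11 mM | the portions of reagent follow each other after 1.0 h, the first at the start | 25 h |
| oak | 0.30 M | 0.150 M (in portions, 3) | 11 mM | the portions of reagent follow each other after 4.0 h, the first at the start | 25 h |

- theta (time / h: target / %): 2.00: 0; 6.00: 4; 12.0: 16; 20.0: 26
- gamma (time / h: target / %): 1.33: 2; 3.00: 6; 8.00: 9; 20.0: 35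
- zeta (time / h: target / %): 4.00: 6; 8.00: 16; 12.0: 27; 20.0: 45

(standard deviation of a reading: 2 percentage points)

- percentages count the whole charge, also what has not yet gone in
- a reading or a percentage of target counts all its forms, free or not

1. ranking by amount of target, in percent of the substrate charged, from high to low, at 25 h (birch / alder / elm / ash / oak)
2. the amount of target, in percent of the substrate charged of the flask you put first, at 25 h
3. the amount of target, in percent of the substrate charged of the flask you put last, at 25 h

The three runs share 0.10 M of substrate, so they cannot test that claim. They do give a measure that can be carried between flasks: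

pace, zeta = 45% × 0.10 M / (25 mM × 20.0 h) = 0.0900 h⁻¹

This 0.0900 h⁻¹, the target made per catalyst charged per hour, averaged from the start, is a turnover frequency. Gamma, with 0.69 M of reagent against zeta's 0.15 M, reads 0.159 h⁻¹, faster. Zeta at 4.00 h, with its first portions in, reads a slower 0.0600 h⁻¹.

Percent of target is then pace × catalyst × time / substrate. Alder is rich in reagent, so it takes gamma's pace. Birch has zeta's reagent schedule, so it takes zeta's. Elm holds one portion for its first 15 h of 25 h, so it takes zeta's early pace:

alder: 0.159 h⁻¹ × 40 mM × 25 h / 0.20 M = 79.5%

elm: 0.0600 h⁻¹ × 40 mM × 25 h / 0.10 M = 60.0%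

birch: 0.0900 h⁻¹ × 11 mM × 25 h / 0.10 M = 24.7%

Ash and oak test the substrate charge, and two reckonings are open for them. The one-step world keeps birch's percent, while a fixed pace gives these:

ash: 16.5%

oak: 8.25%

With the fixed pace, this reckoning runs alder, elm, birch, ash, oak. The forecast reads alder > elm > ash > birch > oak, with 83% (68% to 94%) first and 25% (14% to 33%) last, so it differs from this reckoning in placing ash above birch, and it says “The last three are close.”

The flasks give alder > elm > birch > ash > oak: alder 84.2%, elm 53.9%, birch 32.4%, ash 30.1%, oak 20.6%.

    reagent + free catalyst ⇌ catalyst intermediate A (K = 10.0 M⁻¹, k = 96.0 M⁻¹ h⁻¹)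
    substrate + catalyst intermediate A → catalyst intermediate B (k = 4.50 M⁻¹ h⁻¹)
    catalyst intermediate B → free catalyst + target (k = 0.440 h⁻¹)
    crystals ⇌ target, rate k4*(cs4 - [target]) while solid is left; crystals form when [target] > cs4 (solubility = 0.0590 M, k = 1.90 h⁻¹)

Oak's 20.6% of 0.30 M is a pace of 0.224 h⁻¹, above zeta's 0.0900 h⁻¹. The neighbour is oak with 1.2 M of substrate. Zeta's pace gives it 2.06%, and the flask gives 7.67%. That is a pace of 0.335 h⁻¹, faster than oak's and slower than k3, 0.44 h⁻¹. Its percent is lower than oak's, yet its target is 0.0920 M against oak's 0.0618 M. At 25.0 h, catalyst intermediate B holds 74.0% of the neighbour's catalyst.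

Readings and results come from a simulation with constants of no real substance; noise was put on by code.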